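**Retrosynthetic overview**
1. The C14 acetate (α'-acetoxylation of the enone) and the C2 tiglate are installed last; the ten-membered ring is opened at the (Z)-C5=C6 olefin (ring-closing metathesis).
2. The resulting seco-diene is cut at C8–C9 (sp2–sp3 Negishi coupling) into cyclohexenone iodide 16 (C1–C5, C9–C16, C20) and bromobutenolide 25 (C6–C8, C17–C19).
3. Fragment 16: enantioselective Diels–Alder reaction (C1), catalyst-controlled organozinc addition (C2), CBS reduction then [2,3]-Wittig–Still shift (C10, C9), allylic oxidation (C13 ketone).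
4. Fragment 25: (R)-α-hydroxy-γ-butyrolactone gives C7; Dieckmann closure to the tetronic acid, bromination, selenoxide elimination to the vinyl group.
5. Ring order: six-membered ring (Diels–Alder) and butenolide (Dieckmann) in separate branches, ten-membered ring last.

Assumption: the SMILES is taken as the full definition of CNP0218548.3; the (R)-oxazaborolidinium catalyst of step 2 is taken to give (R)-4, and its mirror-image catalyst would be used if the sense proved opposite.

Labels (briarane numbering, used for all intermediates): C1 quaternary carbon (CH3-15); C2 CH–O; C3, C4 CH2; C5(CH3-16)=C6; C7 lactone CH–O; C8=C17(CH3-18); C19 lactone C=O; C9 CH2; C10 CH; C11(CH3-20)=C12; C13 C=O; C14 CH–OAc. The target is (1R,2S,5Z,7R,10R,14S).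

**Route**

Step 1
Reactants: 1 3-methylbut-3-en-2-one
Product: 2 triisopropyl[(3-methylbuta-1,3-dien-2-yl)oxy]silane
Conditions: TIPSOTf, Et3N, CH2Cl2, 0 °C
Reagents that add atoms: triisopropylsilyl trifluoromethanesulfonate, CC(C)[Si](C(C)C)(C(C)C)OS(=O)(=O)C(F)(F)F
Why: Soft enolisation and O-silylation of the methyl ketone (only the CH3 is enolisable) gives the 2-silyloxy diene as a TIPS enol ether robust enough for the Lewis-acidic cycloaddition.

Step 2
Reactants: 2 triisopropyl[(3-methylbuta-1,3-dien-2-yl)oxy]silane; 3 2-methylprop-2-enal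
Product: 4 (1R)-1,3-dimethyl-4-[(triisopropylsilyl)oxy]cyclohex-3-ene-1-carbaldehyde
Conditions: (R)-B-(o-tolyl)oxazaborolidine from (R)-α,α-diphenylprolinol, activated with Tf2NH (20 mol%), CH2Cl2, −78 → −40 °C
Reagents that add atoms: none
Why: Enantioselective Diels–Alder reaction in which the silyloxy-activated diene terminus bonds to the enal β-carbon ("para" orientation), so that CHO and CH3 sit on the new quaternary C1, whose configuration is fixed by the open face of the boron-bound s-trans enal in the chiral oxazaborolidinium complex.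

Step 3
Reactants: 4 (1R)-1,3-dimethyl-4-[(triisopropylsilyl)oxy]cyclohex-3-ene-1-carbaldehyde
Product: 5 (1R)-1,3-dimethyl-4-oxocyclohex-2-ene-1-carbaldehyde
Conditions: Pd(OAc)2 (1.05 equiv), MeCN, 25–40 °C
Reagents that add atoms: none
Why: Saegusa–Ito oxidation of the regiodefined silyl enol ether (palladium enolate, then β-hydride elimination into the ring) places the enone at C12(=O)–C11=C10 without touching the non-enolisable aldehyde or C1.

Step 4
Reactants: 6 3-methylbut-3-en-1-ol
Product: 7 4-iodo-2-methylbut-1-ene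
Conditions: I2, PPh3, imidazole, CH2Cl2, 0 °C → rt
Reagents that add atoms: iodine, II
Why: Appel-type iodination of the primary alcohol by SN2 displacement of the alkoxyphosphonium ion.

Step 5
Reactants: 7 4-iodo-2-methylbut-1-ene
Product: 8 bis(3-methylbut-3-en-1-yl)zinc
Conditions: Et2Zn (neat, excess), CuI (0.3 mol%), 50 °C; EtI and excess Et2Zn removed in vacuo, residue taken up in toluene
Reagents that add atoms: diethylzinc, CC[Zn]CC
Why: Copper-catalysed iodine–zinc exchange of a primary alkyl iodide gives the salt-free dialkylzinc required for a ligand-controlled carbonyl addition.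

Step 6
Reactants: 5 (1R)-1,3-dimethyl-4-oxocyclohex-2-ene-1-carbaldehyde; 8 bis(3-methylbut-3-en-1-yl)zinc
Product: 9 (4R)-4-[(1S)-1-hydroxy-4-methylpent-4-en-1-yl]-2,4-dimethylcyclohex-2-en-1-one
Conditions: Ti(OiPr)4 (2 equiv), (1R,2R)-N,N'-(cyclohexane-1,2-diyl)bis(trifluoromethanesulfonamide) (8 mol%), toluene, −20 °C; then aq. HCl
Reagents that add atoms: none
Why: Titanium–bis(sulfonamide)-catalysed enantioselective dialkylzinc addition is chemoselective for the aldehyde over the enone, and because the two ring arms at C1 give no substrate bias the (R,R)-ligand alone sets the (S)-carbinol at C2.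

Step 7
Reactants: 9 (4R)-4-[(1S)-1-hydroxy-4-methylpent-4-en-1-yl]-2,4-dimethylcyclohex-2-en-1-one
Product: 10 (4R)-2,4-dimethyl-4-{(1S)-4-methyl-1-[(triethylsilyl)oxy]pent-4-en-1-yl}cyclohex-2-en-1-one
Conditions: TESCl, imidazole, DMF, rt
Reagents that add atoms: chlorotriethylsilane, CC[Si](Cl)(CC)CC
Why: Silylation masks the hindered C2 hydroxyl so that only the C12 oxygen is alkylated and metallated in the next steps.

Step 8
Reactants: 10 (4R)-2,4-dimethyl-4-{(1S)-4-methyl-1-[(triethylsilyl)oxy]pent-4-en-1-yl}cyclohex-2-en-1-one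
Product: 11 (1R,4R)-2,4-dimethyl-4-{(1S)-4-methyl-1-[(triethylsilyl)oxy]pent-4-en-1-yl}cyclohex-2-en-1-ol
Conditions: (S)-2-methyl-CBS-oxazaborolidine (0.3 equiv), catecholborane, toluene, −78 °C
Reagents that add atoms: none
Why: Corey–Bakshi–Shibata reduction in which the α-methylated alkene arm acts as the large group, so the (S)-catalyst gives the (12R)-alcohol with the C12–O bond on the ring face of CH3-15 and anti to the C2 side chain, while catecholborane spares the 1,1-disubstituted alkene.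

Step 9
Reactants: 11 (1R,4R)-2,4-dimethyl-4-{(1S)-4-methyl-1-[(triethylsilyl)oxy]pent-4-en-1-yl}cyclohex-2-en-1-ol
Product: 12 tributyl({[(1R,4R)-2,4-dimethyl-4-{(1S)-4-methyl-1-[(triethylsilyl)oxy]pent-4-en-1-yl}cyclohex-2-en-1-yl]oxy}methyl)stannane
Conditions: KH, THF, 0 °C; then Bu3SnCH2I, rt
Reagents that add atoms: (iodomethyl)tributylstannane, CCCC[Sn](CCCC)(CCCC)CI
Why: Williamson etherification of the potassium alkoxide places the one-carbon unit that becomes C9 on the C12 oxygen.

Step 10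
Reactants: 12 tributyl({[(1R,4R)-2,4-dimethyl-4-{(1S)-4-methyl-1-[(triethylsilyl)oxy]pent-4-en-1-yl}cyclohex-2-en-1-yl]oxy}methyl)stannane
Product: 14 [(1R,6R)-2,6-dimethyl-6-{(1S)-4-methyl-1-[(triethylsilyl)oxy]pent-4-en-1-yl}cyclohex-2-en-1-yl]methanol, via lithiomethyl ether 13 (not isolated)
Conditions: n-BuLi, THF, −78 → −40 °C; then aq. NH4Cl
Reagents that add atoms: none
Why: Wittig–Still [2,3]-sigmatropic rearrangement in which tin–lithium exchange gives the α-alkoxymethyllithium, which shifts suprafacially from O-12 to C10 on the face that carried the oxygen (cis to CH3-15, trans to the C2 chain), setting C10 and moving the alkene to C11=C12.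

Step 11
Reactants: 14 [(1R,6R)-2,6-dimethyl-6-{(1S)-4-methyl-1-[(triethylsilyl)oxy]pent-4-en-1-yl}cyclohex-2-en-1-yl]methanol
Product: 15 triethyl({(1S)-1-[(1R,2R)-2-(iodomethyl)-1,3-dimethylcyclohex-3-en-1-yl]-4-methylpent-4-en-1-yl}oxy)silane
Conditions: I2, PPh3, imidazole, CH2Cl2, 0 °C
Reagents that add atoms: iodine, II
Why: Appel-type iodination of the only free (primary) hydroxyl gives the C9 iodide, with no neighbouring free alcohol that could close a tetrahydrofuran.

Step 12
Reactants: 15 triethyl({(1S)-1-[(1R,2R)-2-(iodomethyl)-1,3-dimethylcyclohex-3-en-1-yl]-4-methylpent-4-en-1-yl}oxy)silane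
Product: 16 (4R,5R)-4-(iodomethyl)-3,5-dimethyl-5-{(1S)-4-methyl-1-[(triethylsilyl)oxy]pent-4-en-1-yl}cyclohex-2-en-1-one
Conditions: CrO3, 3,5-dimethylpyrazole, CH2Cl2, −20 °C
Reagents that add atoms: chromium trioxide, O=[Cr](=O)=O
Why: Chromium-mediated allylic oxidation converts the only ring methylene allylic to the trisubstituted C11=C12 alkene (C13) into the enone, the tertiary C10–H being shielded by the adjacent quaternary centre and the side-chain 1,1-disubstituted alkene being far less reactive (as in limonene-to-carvone oxidations).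

Step 13
Reactants: 17 (3R)-3-hydroxyoxolan-2-one
Product: 18 (2R)-2-hydroxy-4-(phenylselanyl)butanoic acid
Conditions: PhSeSePh, Na, THF, reflux; then 17, HMPA, 65 °C; then aq. HCl
Reagents that add atoms: diphenyl diselenide, c1ccc(cc1)[Se][Se]c1ccccc1
Why: SN2 opening of the lactone at the O–CH2 carbon by the soft, weakly basic selenolate gives the acid without touching the stereocentre that becomes C7.

Step 14
Reactants: 18 (2R)-2-hydroxy-4-(phenylselanyl)butanoic acid
Product: 19 methyl (2R)-2-hydroxy-4-(phenylselanyl)butanoate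
Conditions: MeOH, H2SO4 (cat.), rt
Reagents that add atoms: methanol, CO
Why: Fischer esterification provides the ester electrophile for the Dieckmann closure under acid conditions that leave the selenide and the α-stereocentre intact.

Step 15
Reactants: 19 methyl (2R)-2-hydroxy-4-(phenylselanyl)butanoate; 20 propanoyl chloride
Product: 21 methyl (2R)-4-(phenylselanyl)-2-(propanoyloxy)butanoate
Conditions: pyridine, DMAP (cat.), CH2Cl2, 0 °C
Reagents that add atoms: none
Why: O-Acylation (nucleophilic acyl substitution) installs the propionate that supplies C17, CH3-18 and the lactone carbonyl C19.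

Step 16
Reactants: 21 methyl (2R)-4-(phenylselanyl)-2-(propanoyloxy)butanoate
Product: 22 (5R)-4-hydroxy-3-methyl-5-[2-(phenylselanyl)ethyl]furan-2(5H)-one
Conditions: LiN(SiMe3)2 (2.2 equiv), THF, −78 → 0 °C; then aq. HCl
Reagents that add atoms: none
Why: Dieckmann condensation of the propionate enolate onto the methyl ester closes the tetronic acid, which is held as its delocalised tetronate salt so that C7 is not epimerised.

Step 17
Reactants: 22 (5R)-4-hydroxy-3-methyl-5-[2-(phenylselanyl)ethyl]furan-2(5H)-one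
Product: 23 (5R)-4-bromo-3-methyl-5-[2-(phenylselanyl)ethyl]furan-2(5H)-one
Conditions: (COBr)2, DMF, CH2Cl2, 0 °C → rt
Reagents that add atoms: oxalyl bromide, O=C(Br)C(Br)=O
Why: Vilsmeier-type activation of the vinylogous acid followed by addition–elimination of bromide turns the C8 enol into the β-bromobutenolide needed for cross-coupling.

Step 18
Reactants: 23 (5R)-4-bromo-3-methyl-5-[2-(phenylselanyl)ethyl]furan-2(5H)-one
Product: 25 (5R)-4-bromo-5-ethenyl-3-methylfuran-2(5H)-one, via selenoxide 24 (not isolated)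
Conditions: H2O2 (30%), THF, 0 → 40 °C
Reagents that add atoms: none
Why: Selenoxide syn-elimination toward the only β-hydrogens unveils the C6 vinyl group under non-basic conditions that do not epimerise C7.

Step 19
Reactants: 16 (4R,5R)-4-(iodomethyl)-3,5-dimethyl-5-{(1S)-4-methyl-1-[(triethylsilyl)oxy]pent-4-en-1-yl}cyclohex-2-en-1-one; 25 (5R)-4-bromo-5-ethenyl-3-methylfuran-2(5H)-one
Product: 27 (4R,5R)-4-{[(2R)-2-ethenyl-4-methyl-5-oxo-2,5-dihydrofuran-3-yl]methyl}-3,5-dimethyl-5-{(1S)-4-methyl-1-[(triethylsilyl)oxy]pent-4-en-1-yl}cyclohex-2-en-1-one, via alkylzinc iodide 26 (not isolated)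
Conditions: Zn dust, LiCl, THF, 35 °C; then 25, Pd2(dba)3 (2.5 mol%), tri(2-furyl)phosphine (10 mol%), THF, rt
Reagents that add atoms: none
Why: Negishi coupling in which zinc inserts into the primary C–I bond (enone and silyl ether tolerated) and zerovalent palladium, adding oxidatively to the activated β-bromo enoate faster than it ionises the allylic lactone, forms the C8–C9 sp2–sp3 bond under neutral conditions that preserve C7 and C10.

Step 20
Reactants: 27 (4R,5R)-4-{[(2R)-2-ethenyl-4-methyl-5-oxo-2,5-dihydrofuran-3-yl]methyl}-3,5-dimethyl-5-{(1S)-4-methyl-1-[(triethylsilyl)oxy]pent-4-en-1-yl}cyclohex-2-en-1-one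
Product: 28 (1R,2S,5Z,7R,10R)-13-oxo-2-[(triethylsilyl)oxy]briara-5,8(17),11-trien-19,7-olide
Conditions: second-generation Hoveyda–Grubbs catalyst RuCl2(=CH-C6H4-2-OiPr)(H2IMes) (15 mol%), 1,4-benzoquinone (10 mol%), toluene (1 mM), 80 °C
Reagents that add atoms: none
Why: Ring-closing metathesis between the C6 vinyl group and the 1,1-disubstituted C5 alkene closes the ten-membered ring, the (Z)-olefin being expected because the trans-fused cyclohexenone and the planar butenolide hold C4 and C7 on the same side of the forming double bond.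

Step 21
Reactants: 28 (1R,2S,5Z,7R,10R)-13-oxo-2-[(triethylsilyl)oxy]briara-5,8(17),11-trien-19,7-olide
Product: 29 (1R,2S,5Z,7R,10R)-2-hydroxy-13-oxobriara-5,8(17),11-trien-19,7-olide
Conditions: HF·pyridine, pyridine, THF, 0 °C → rt
Reagents that add atoms: none
Why: Fluoride-mediated desilylation under buffered, non-basic conditions frees the C2 hydroxyl without epimerising C7 or C10.

Step 22
Reactants: 29 (1R,2S,5Z,7R,10R)-2-hydroxy-13-oxobriara-5,8(17),11-trien-19,7-olide; 30 (2E)-2-methylbut-2-enoyl chloride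
Product: 31 (1R,2S,5Z,7R,10R)-13-oxo-2-[(2E)-2-methylbut-2-enoyloxy]briara-5,8(17),11-trien-19,7-olide
Conditions: pyridine, DMAP (cat.), CH2Cl2, rt
Reagents that add atoms: none
Why: DMAP-catalysed acylation in weakly basic pyridine esterifies the hindered C2 alcohol without epimerising the butenolide C7–H and with retention of the (E)-tigloyl geometry.

Step 23
Reactants: 31 (1R,2S,5Z,7R,10R)-13-oxo-2-[(2E)-2-methylbut-2-enoyloxy]briara-5,8(17),11-trien-19,7-olide
Product: 32 (1R,2S,5Z,7R,10R,14S)-14-acetoxy-13-oxo-2-[(2E)-2-methylbut-2-enoyloxy]briara-5,8(17),11-trien-19,7-olide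
Conditions: Mn(OAc)3·2H2O (4 equiv), benzene, reflux (Dean–Stark)
Reagents that add atoms: manganese triacetate, CC(=O)[O-].CC(=O)[O-].CC(=O)[O-].[Mn+3]
Why: α'-Acetoxylation of the enone with manganese triacetate, in which the trivalent-manganese enolate at C14 (the only α'-position) transfers acetate axially and anti to the axial CH3-15 of the rigid trans-fused bicycle, giving the 14-acetate trans to CH3-15 and cis to the C1–C2 bond.

**Compound list**

1 | 3-methylbut-3-en-2-one | CC(=O)C(C)=C | starting material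
2 | triisopropyl[(3-methylbuta-1,3-dien-2-yl)oxy]silane | C=C(O[Si](C(C)C)(C(C)C)C(C)C)C(C)=C | intermediate
3 | 2-methylprop-2-enal (methacrolein) | C=C(C)C=O | starting material
4 | (1R)-1,3-dimethyl-4-[(triisopropylsilyl)oxy]cyclohex-3-ene-1-carbaldehyde | O=C[C@]1(C)CCC(O[Si](C(C)C)(C(C)C)C(C)C)=C(C)C1 | intermediate
5 | (1R)-1,3-dimethyl-4-oxocyclohex-2-ene-1-carbaldehyde | O=C[C@]1(C)CCC(=O)C(C)=C1 | intermediate
6 | 3-methylbut-3-en-1-ol | C=C(C)CCO | starting material
7 | 4-iodo-2-methylbut-1-ene | C=C(C)CCI | intermediate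
8 | bis(3-methylbut-3-en-1-yl)zinc | C=C(C)CC[Zn]CCC(C)=C | intermediate
9 | (4R)-4-[(1S)-1-hydroxy-4-methylpent-4-en-1-yl]-2,4-dimethylcyclohex-2-en-1-one | O[C@@H](CCC(C)=C)[C@]1(C)CCC(=O)C(C)=C1 | intermediate
10 | (4R)-2,4-dimethyl-4-{(1S)-4-methyl-1-[(triethylsilyl)oxy]pent-4-en-1-yl}cyclohex-2-en-1-one | CC[Si](CC)(CC)O[C@@H](CCC(C)=C)[C@]1(C)CCC(=O)C(C)=C1 | intermediate
11 | (1R,4R)-2,4-dimethyl-4-{(1S)-4-methyl-1-[(triethylsilyl)oxy]pent-4-en-1-yl}cyclohex-2-en-1-ol | CC[Si](CC)(CC)O[C@@H](CCC(C)=C)[C@]1(C)CC[C@@H](O)C(C)=C1 | intermediate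
12 | tributyl({[(1R,4R)-2,4-dimethyl-4-{(1S)-4-methyl-1-[(triethylsilyl)oxy]pent-4-en-1-yl}cyclohex-2-en-1-yl]oxy}methyl)stannane | CC[Si](CC)(CC)O[C@@H](CCC(C)=C)[C@]1(C)CC[C@@H](OC[Sn](CCCC)(CCCC)CCCC)C(C)=C1 | intermediate
13 | lithiomethyl ether: ({[(1R,4R)-2,4-dimethyl-4-{(1S)-4-methyl-1-[(triethylsilyl)oxy]pent-4-en-1-yl}cyclohex-2-en-1-yl]oxy}methyl)lithium (not isolated) | CC[Si](CC)(CC)O[C@@H](CCC(C)=C)[C@]1(C)CC[C@@H](OC[Li])C(C)=C1 | intermediate
14 | [(1R,6R)-2,6-dimethyl-6-{(1S)-4-methyl-1-[(triethylsilyl)oxy]pent-4-en-1-yl}cyclohex-2-en-1-yl]methanol | CC[Si](CC)(CC)O[C@@H](CCC(C)=C)[C@]1(C)CCC=C(C)[C@H]1CO | intermediate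
15 | triethyl({(1S)-1-[(1R,2R)-2-(iodomethyl)-1,3-dimethylcyclohex-3-en-1-yl]-4-methylpent-4-en-1-yl}oxy)silane | CC[Si](CC)(CC)O[C@@H](CCC(C)=C)[C@]1(C)CCC=C(C)[C@H]1CI | intermediate
16 | (4R,5R)-4-(iodomethyl)-3,5-dimethyl-5-{(1S)-4-methyl-1-[(triethylsilyl)oxy]pent-4-en-1-yl}cyclohex-2-en-1-one | CC[Si](CC)(CC)O[C@@H](CCC(C)=C)[C@]1(C)CC(=O)C=C(C)[C@H]1CI | intermediate
17 | (3R)-3-hydroxyoxolan-2-one [(R)-α-hydroxy-γ-butyrolactone] | O[C@@H]1CCOC1=O | starting material
18 | (2R)-2-hydroxy-4-(phenylselanyl)butanoic acid | O[C@H](CC[Se]c1ccccc1)C(=O)O | intermediate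
19 | methyl (2R)-2-hydroxy-4-(phenylselanyl)butanoate | O[C@H](CC[Se]c1ccccc1)C(=O)OC | intermediate
20 | propanoyl chloride | CCC(Cl)=O | starting material
21 | methyl (2R)-4-(phenylselanyl)-2-(propanoyloxy)butanoate | CCC(=O)O[C@H](CC[Se]c1ccccc1)C(=O)OC | intermediate
22 | (5R)-4-hydroxy-3-methyl-5-[2-(phenylselanyl)ethyl]furan-2(5H)-one | O=C1O[C@H](CC[Se]c2ccccc2)C(O)=C1C | intermediate
23 | (5R)-4-bromo-3-methyl-5-[2-(phenylselanyl)ethyl]furan-2(5H)-one | O=C1O[C@H](CC[Se]c2ccccc2)C(Br)=C1C | intermediate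
24 | selenoxide: (5R)-4-bromo-3-methyl-5-[2-(benzeneseleninyl)ethyl]furan-2(5H)-one (Se configuration undefined; not isolated) | O=C1O[C@H](CC[Se](=O)c2ccccc2)C(Br)=C1C | intermediate
25 | (5R)-4-bromo-5-ethenyl-3-methylfuran-2(5H)-one | O=C1O[C@H](C=C)C(Br)=C1C | intermediate
26 | alkylzinc iodide: iodo{[(1R,6R)-2,6-dimethyl-6-{(1S)-4-methyl-1-[(triethylsilyl)oxy]pent-4-en-1-yl}-4-oxocyclohex-2-en-1-yl]methyl}zinc (not isolated) | CC[Si](CC)(CC)O[C@@H](CCC(C)=C)[C@]1(C)CC(=O)C=C(C)[C@H]1C[Zn]I | intermediate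
27 | (4R,5R)-4-{[(2R)-2-ethenyl-4-methyl-5-oxo-2,5-dihydrofuran-3-yl]methyl}-3,5-dimethyl-5-{(1S)-4-methyl-1-[(triethylsilyl)oxy]pent-4-en-1-yl}cyclohex-2-en-1-one | CC[Si](CC)(CC)O[C@@H](CCC(C)=C)[C@]1(C)CC(=O)C=C(C)[C@H]1CC1=C(C)C(=O)O[C@@H]1C=C | intermediate
28 | (1R,2S,5Z,7R,10R)-13-oxo-2-[(triethylsilyl)oxy]briara-5,8(17),11-trien-19,7-olide (cyclohex-2-enone trans-fused to the ten-membered ring, which carries the (Z)-C5=C6 alkene and the C7/C8 α-methylbutenolide) | CC[Si](CC)(CC)O[C@H]1CC/C(C)=C\[C@H]2OC(=O)C(C)=C2C[C@@H]2C(C)=CC(=O)C[C@@]12C | intermediate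
29 | (1R,2S,5Z,7R,10R)-2-hydroxy-13-oxobriara-5,8(17),11-trien-19,7-olide | O[C@H]1CC/C(C)=C\[C@H]2OC(=O)C(C)=C2C[C@@H]2C(C)=CC(=O)C[C@@]12C | intermediate
30 | (2E)-2-methylbut-2-enoyl chloride (tigloyl chloride) | C/C=C(\C)C(Cl)=O | starting material
31 | (1R,2S,5Z,7R,10R)-13-oxo-2-[(2E)-2-methylbut-2-enoyloxy]briara-5,8(17),11-trien-19,7-olide (14-deacetoxy target) | C/C=C(\C)C(=O)O[C@H]1CC/C(C)=C\[C@H]2OC(=O)C(C)=C2C[C@@H]2C(C)=CC(=O)C[C@@]12C | intermediate
32 | (1R,2S,5Z,7R,10R,14S)-14-acetoxy-13-oxo-2-[(2E)-2-methylbut-2-enoyloxy]briara-5,8(17),11-trien-19,7-olide (CNP0218548.3) | C/C=C(\C)C(=O)O[C@H]1CC/C(C)=C\[C@H]2OC(=O)C(C)=C2C[C@@H]2C(C)=CC(=O)[C@@H](OC(C)=O)[C@@]12C | target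

**Step count**

Total step count: 23.
Longest linear sequence: 15 steps (steps 1, 2, 3, 6, 7, 8, 9, 10, 11, 12, 19, 20, 21, 22, 23). The butenolide branch (steps 13–18) and the zinc-reagent branch (steps 4–5) run in parallel.

**Steps most likely to fail, with fallbacks**

Step 19 (Negishi union of 16 and 25). The risks are an unstable zinc reagent next to the enone and ionisation of the vinyl lactone by zerovalent palladium. Fallback: no organometallic is prepared, and iodide 16 and bromide 25 are joined as two electrophiles in a nickel-catalysed reductive cross-electrophile coupling (NiBr2·dme, 4,4'-di-tert-butyl-2,2'-bipyridine, Mn powder, NaI, DMA, rt), the C9 radical from 16 being captured by the alkenylnickel species formed from 25. This sets out from 16 (with 25) and returns to the route at 27; no new compound is isolated.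

Step 20 (ring-closing metathesis to a ten-membered ring with a trisubstituted olefin). The risks are dimerisation, no closure, or the (E)-isomer. Fallback: the ring is closed before the rigid butenolide exists. The route is left at 16, whose zinc reagent 26 is acylated in a Fukuyama coupling (PdCl2(PPh3)2, THF) with the thioester S-ethyl (2R)-2-[(triethylsilyl)oxy]but-3-enethioate F1 (from (R)-2-hydroxybut-3-enoic acid) to give the acyclic silyloxy ketone diene F2. Ring-closing metathesis of this more flexible substrate gives the ten-membered bis-silyl keto ether F3. HF·pyridine removes both silyl groups to give the diol F4. The less hindered C7 hydroxyl is esterified with 2-(diethoxyphosphoryl)propanoic acid (DCC, DMAP cat.) to give the phosphonate ester F5. An intramolecular Horner–Wadsworth–Emmons reaction onto the C8 ketone (LiCl, i-Pr2NEt, MeCN) then forms the butenolide and rejoins the route at alcohol 29.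

Step 23 (late α'-acetoxylation). The risks are transannular radical cyclisation onto C5=C6 and oxidation at the butenolide. Fallback: the C14 oxygen is installed on the monocyclic fragment before the coupling. The route is left at 16, which is deprotonated at C14 (LiN(SiMe3)2, THF, −78 °C) and oxidised with 2-(phenylsulfonyl)-3-phenyloxaziridine to the 14-hydroxy enone F6. Acetylation (Ac2O, pyridine, DMAP) gives the 14-acetoxy iodide F7. Zinc insertion gives the acetoxy zinc reagent F8, and Negishi coupling with 25 gives the acetoxy seco-diene F9. Ring-closing metathesis gives the macrocyclic acetoxy silyl ether F10, HF·pyridine gives the macrocyclic acetoxy alcohol F11, and tigloylation with 30 returns to the route at 32. The C14 configuration then rests on the facial bias of the monocyclic enolate and must be checked at F6, where the epimers can be separated.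

**Further compounds**

F0 | step 19 | none | none
F1 | step 20 | S-ethyl (2R)-2-[(triethylsilyl)oxy]but-3-enethioate | CCSC(=O)[C@H](O[Si](CC)(CC)CC)C=C
F2 | step 20 | acyclic silyloxy ketone diene: (4R,5R)-3,5-dimethyl-5-{(1S)-4-methyl-1-[(triethylsilyl)oxy]pent-4-en-1-yl}-4-{(3R)-2-oxo-3-[(triethylsilyl)oxy]pent-4-en-1-yl}cyclohex-2-en-1-one | CC[Si](CC)(CC)O[C@@H](CCC(C)=C)[C@]1(C)CC(=O)C=C(C)[C@H]1CC(=O)[C@H](O[Si](CC)(CC)CC)C=C
F3 | step 20 | ten-membered bis-silyl keto ether: (1R,2S,5Z,7R,10R)-1,5,11-trimethyl-2,7-bis[(triethylsilyl)oxy]bicyclo[8.4.0]tetradeca-5,11-diene-8,13-dione | CC[Si](CC)(CC)O[C@H]1CC/C(C)=C\[C@@H](O[Si](CC)(CC)CC)C(=O)C[C@@H]2C(C)=CC(=O)C[C@@]12C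
F4 | step 20 | diol: (1R,2S,5Z,7R,10R)-2,7-dihydroxy-1,5,11-trimethylbicyclo[8.4.0]tetradeca-5,11-diene-8,13-dione | O[C@H]1CC/C(C)=C\[C@@H](O)C(=O)C[C@@H]2C(C)=CC(=O)C[C@@]12C
F5 | step 20 | phosphonate ester: (1R,2S,5Z,7R,10R)-2-hydroxy-1,5,11-trimethyl-8,13-dioxobicyclo[8.4.0]tetradeca-5,11-dien-7-yl 2-(diethoxyphosphoryl)propanoate | O[C@H]1CC/C(C)=C\[C@@H](OC(=O)C(C)P(=O)(OCC)OCC)C(=O)C[C@@H]2C(C)=CC(=O)C[C@@]12C
F6 | step 23 | 14-hydroxy enone: 16 carrying OH at C14, trans to CH3-15 | CC[Si](CC)(CC)O[C@@H](CCC(C)=C)[C@]1(C)[C@H](O)C(=O)C=C(C)[C@H]1CI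
F7 | step 23 | 14-acetoxy iodide: 16 carrying OAc at C14, trans to CH3-15 | CC[Si](CC)(CC)O[C@@H](CCC(C)=C)[C@]1(C)[C@H](OC(C)=O)C(=O)C=C(C)[C@H]1CI
F8 | step 23 | acetoxy zinc reagent: 26 carrying OAc at C14 | CC[Si](CC)(CC)O[C@@H](CCC(C)=C)[C@]1(C)[C@H](OC(C)=O)C(=O)C=C(C)[C@H]1C[Zn]I
F9 | step 23 | acetoxy seco-diene: 27 carrying OAc at C14 | CC[Si](CC)(CC)O[C@@H](CCC(C)=C)[C@]1(C)[C@H](OC(C)=O)C(=O)C=C(C)[C@H]1CC1=C(C)C(=O)O[C@@H]1C=C
F10 | step 23 | macrocyclic acetoxy silyl ether: 28 carrying OAc at C14 | CC[Si](CC)(CC)O[C@H]1CC/C(C)=C\[C@H]2OC(=O)C(C)=C2C[C@@H]2C(C)=CC(=O)[C@@H](OC(C)=O)[C@@]12C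
F11 | step 23 | macrocyclic acetoxy alcohol: 29 carrying OAc at C14 | O[C@H]1CC/C(C)=C\[C@H]2OC(=O)C(C)=C2C[C@@H]2C(C)=CC(=O)[C@@H](OC(C)=O)[C@@]12C
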